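**Retrosynthetic overview**
1. Siphulin ⇐ hydrogenolysis of its tetrabenzyl derivative (three aryl benzyl ethers, one benzyl ester), so the decarboxylation-prone dihydroxybenzoic acid is unveiled last under neutral conditions.
2. The pyranone ring is the only ring built (both benzene rings are bought) ⇐ acid cyclodehydration of a 1-(2-hydroxyaryl)butane-1,3-dione.
3. 1,3-Diketone ⇐ intermolecular crossed Claisen condensation joining the two fragments: dilithium enolate of a 4-benzyloxy-6-heptyl-2-hydroxyacetophenone (fragment A) plus the aliphatic methyl ester of a benzyl-protected 3,5-dihydroxyhomophthalate (fragment B).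
4. Fragment A ⇐ 1-bromo-3,5-dimethoxybenzene: Kumada heptylation, Friedel–Crafts acetylation, demethylation, selective 4-O-benzylation.
5. Fragment B ⇐ methyl 3,5-dihydroxyphenylacetate: O-benzylation, Vilsmeier formylation, Pinnick oxidation, benzyl esterification.

Assumption: siphulin as drawn has no stereocentre and no stereogenic double bond, so it is achiral and the route needs no asymmetric step; every numbered compound is achiral.

**Fragment A**

Step 1
Reactants: 1 1-bromo-3,5-dimethoxybenzene; 2 n-heptylmagnesium bromide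
Product: 3 1-heptyl-3,5-dimethoxybenzene
Conditions: NiCl2(dppp) (2 mol %), Et2O, 0 °C → reflux, 12 h; aq. NH4Cl
Reagents that add atoms: none
Why: Kumada–Corriu cross-coupling of an aryl bromide with a primary alkyl Grignard reagent, in which the chelating dppp ligand on nickel suppresses β-hydride elimination.

Step 2
Reactants: 3 1-heptyl-3,5-dimethoxybenzene
Product: 4 1-(2-heptyl-4,6-dimethoxyphenyl)ethan-1-one
Conditions: AcCl (1.2 equiv), AlCl3 (1.3 equiv), CH2Cl2, −10 → 0 °C, 2 h; ice/1 M HCl
Reagents that add atoms: acetyl chloride, CC(=O)Cl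
Why: Friedel–Crafts acylation goes para to one methoxy group and ortho to the other (the position next to the heptyl chain), as with orcinol and olivetol dimethyl ethers, because the site between the two methoxy groups is the more hindered.

Step 3
Reactants: 4 1-(2-heptyl-4,6-dimethoxyphenyl)ethan-1-one
Product: 5 1-(2-heptyl-4,6-dihydroxyphenyl)ethan-1-one
Conditions: BBr3 (4 equiv, 1 M in CH2Cl2), CH2Cl2, −78 °C → rt, 16 h; ice-water
Reagents that add atoms: none
Why: Lewis-acid ether cleavage (BBr3 demethylation) removes the carbonyl-chelated ortho methyl ether quickly and the para one on warming, while the aryl ketone and alkyl chain are inert.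

Step 4
Reactants: 5 1-(2-heptyl-4,6-dihydroxyphenyl)ethan-1-one
Product: 6 1-[4-(benzyloxy)-2-heptyl-6-hydroxyphenyl]ethan-1-one
Conditions: BnBr (1.05 equiv), K2CO3 (1.1 equiv), acetone, reflux, 6 h
Reagents that add atoms: benzyl bromide, BrCc1ccccc1
Why: Williamson etherification is selective for the 4-OH because the 6-OH is held in a strong hydrogen bond to the ketone and is far less nucleophilic.

**Fragment B**

Step 5
Reactants: 7 methyl 2-(3,5-dihydroxyphenyl)acetate
Product: 8 methyl 2-[3,5-bis(benzyloxy)phenyl]acetate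
Conditions: BnBr (2.2 equiv), K2CO3 (2.5 equiv), acetone, reflux, 16 h
Reagents that add atoms: benzyl bromide, BrCc1ccccc1
Why: Williamson etherification of both phenols, with a carbonate base too weak to enolise the arylacetate.

Step 6
Reactants: 8 methyl 2-[3,5-bis(benzyloxy)phenyl]acetate
Product: 10 methyl 2-[3,5-bis(benzyloxy)-2-formylphenyl]acetate, via iminium chloride 9 (not isolated)
Conditions: POCl3 (1.3 equiv), DMF, 0 → 60 °C, 3 h; then H2O, 0 °C → rt
Reagents that add atoms: N,N-dimethylformamide, CN(C)C=O; water, O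
Why: Vilsmeier–Haack formylation attacks the position ortho to the side chain and para to a benzyloxy group (the same selectivity as the well-known dimethoxy analogue), and hydrolysis of the iminium salt gives the aldehyde.

Step 7
Reactants: 10 methyl 2-[3,5-bis(benzyloxy)-2-formylphenyl]acetate
Product: 11 2,4-bis(benzyloxy)-6-(2-methoxy-2-oxoethyl)benzoic acid
Conditions: NaClO2 (3 equiv), NaH2PO4 (3 equiv), 2-methyl-2-butene (10 equiv), t-BuOH/THF/H2O, 0 °C → rt, 4 h
Reagents that add atoms: sodium chlorite, [Na+].[O-]Cl=O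
Why: Pinnick oxidation converts the aldehyde to the acid under buffered conditions, and the alkene scavenger traps HOCl so the electron-rich ring is not chlorinated.

Step 8
Reactants: 11 2,4-bis(benzyloxy)-6-(2-methoxy-2-oxoethyl)benzoic acid
Product: 12 benzyl 2,4-bis(benzyloxy)-6-(2-methoxy-2-oxoethyl)benzoate
Conditions: BnBr (1.2 equiv), K2CO3 (1.5 equiv), DMF, rt, 8 h
Reagents that add atoms: benzyl bromide, BrCc1ccccc1
Why: Carboxylate O-alkylation (an SN2 reaction at benzyl bromide) is unaffected by the steric crowding around the benzoate carbonyl and gives two esters of very different reactivity.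

**Fragment union and end game**

Step 9
Reactants: 6 1-[4-(benzyloxy)-2-heptyl-6-hydroxyphenyl]ethan-1-one; 12 benzyl 2,4-bis(benzyloxy)-6-(2-methoxy-2-oxoethyl)benzoate
Product: 14 benzyl 2,4-bis(benzyloxy)-6-{4-[4-(benzyloxy)-2-heptyl-6-hydroxyphenyl]-2,4-dioxobutyl}benzoate, via dilithium enolate-phenoxide 13 (not isolated)
Conditions: 6, LiN(SiMe3)2 (3.2 equiv), THF, −78 °C, 1 h; then 12 (1.1 equiv) in THF, −78 °C → rt, 6 h; cold 1 M HCl
Reagents that add atoms: none
Why: Crossed Claisen condensation in which the methyl-ketone enolate attacks only the unhindered aliphatic methyl ester (the di-ortho-substituted, electron-rich benzyl benzoate is inert), and reversible proton transfers with the enolisable ester are funnelled to product by irreversible formation of the lithium β-diketonate.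

Step 10
Reactants: 14 benzyl 2,4-bis(benzyloxy)-6-{4-[4-(benzyloxy)-2-heptyl-6-hydroxyphenyl]-2,4-dioxobutyl}benzoate
Product: 15 benzyl 2,4-bis(benzyloxy)-6-{[7-(benzyloxy)-5-heptyl-4-oxo-4H-chromen-2-yl]methyl}benzoate
Conditions: p-TsOH·H2O (0.2 equiv), toluene, 80 °C, 2 h
Reagents that add atoms: none
Why: Acid-catalysed cyclodehydration, in which the free phenol adds to the aliphatic ketone and the hemiketal loses water to give the chromone, is much faster than any attack on the hindered benzyl ester.

Step 11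
Reactants: 15 benzyl 2,4-bis(benzyloxy)-6-{[7-(benzyloxy)-5-heptyl-4-oxo-4H-chromen-2-yl]methyl}benzoate
Product: 16 siphulin, 2-[(5-heptyl-7-hydroxy-4-oxo-4H-chromen-2-yl)methyl]-4,6-dihydroxybenzoic acid
Conditions: H2 (1 atm), 10% Pd/C, EtOAc/MeOH 1:1, rt, 2–4 h (stop when debenzylation is complete); filter through Celite
Reagents that add atoms: none
Why: Catalytic hydrogenolysis cleaves the three benzyl ethers and the benzyl ester at room temperature under neutral conditions, faster than reduction of the chromone double bond and without heat or acid that would decarboxylate the product.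

**Compound list**
1 | 1-bromo-3,5-dimethoxybenzene | COc1cc(Br)cc(OC)c1 | starting material
2 | n-heptylmagnesium bromide | CCCCCCC[Mg]Br | starting material
3 | 1-heptyl-3,5-dimethoxybenzene | CCCCCCCc1cc(OC)cc(OC)c1 | intermediate
4 | 1-(2-heptyl-4,6-dimethoxyphenyl)ethan-1-one | CCCCCCCc1cc(OC)cc(OC)c1C(C)=O | intermediate
5 | 1-(2-heptyl-4,6-dihydroxyphenyl)ethan-1-one | CCCCCCCc1cc(O)cc(O)c1C(C)=O | intermediate
6 | 1-[4-(benzyloxy)-2-heptyl-6-hydroxyphenyl]ethan-1-one | CCCCCCCc1cc(OCc2ccccc2)cc(O)c1C(C)=O | intermediate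
7 | methyl 2-(3,5-dihydroxyphenyl)acetate | COC(=O)Cc1cc(O)cc(O)c1 | starting material
8 | methyl 2-[3,5-bis(benzyloxy)phenyl]acetate | COC(=O)Cc1cc(OCc2ccccc2)cc(OCc2ccccc2)c1 | intermediate
9 | N-{[2,4-bis(benzyloxy)-6-(2-methoxy-2-oxoethyl)phenyl]methylidene}-N-methylmethanaminium chloride (not isolated) | COC(=O)Cc1cc(OCc2ccccc2)cc(OCc2ccccc2)c1C=[N+](C)C.[Cl-] | intermediate
10 | methyl 2-[3,5-bis(benzyloxy)-2-formylphenyl]acetate | COC(=O)Cc1cc(OCc2ccccc2)cc(OCc2ccccc2)c1C=O | intermediate
11 | 2,4-bis(benzyloxy)-6-(2-methoxy-2-oxoethyl)benzoic acid | COC(=O)Cc1cc(OCc2ccccc2)cc(OCc2ccccc2)c1C(=O)O | intermediate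
12 | benzyl 2,4-bis(benzyloxy)-6-(2-methoxy-2-oxoethyl)benzoate | COC(=O)Cc1cc(OCc2ccccc2)cc(OCc2ccccc2)c1C(=O)OCc1ccccc1 | intermediate
13 | dilithium 5-(benzyloxy)-3-heptyl-2-(1-oxidoethenyl)phenolate (not isolated) | CCCCCCCc1cc(OCc2ccccc2)cc([O-])c1C([O-])=C.[Li+].[Li+] | intermediate
14 | benzyl 2,4-bis(benzyloxy)-6-{4-[4-(benzyloxy)-2-heptyl-6-hydroxyphenyl]-2,4-dioxobutyl}benzoate (drawn as the diketo tautomer) | CCCCCCCc1cc(OCc2ccccc2)cc(O)c1C(=O)CC(=O)Cc1cc(OCc2ccccc2)cc(OCc2ccccc2)c1C(=O)OCc1ccccc1 | intermediate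
15 | benzyl 2,4-bis(benzyloxy)-6-{[7-(benzyloxy)-5-heptyl-4-oxo-4H-chromen-2-yl]methyl}benzoate | CCCCCCCc1cc(OCc2ccccc2)cc2oc(Cc3cc(OCc4ccccc4)cc(OCc4ccccc4)c3C(=O)OCc3ccccc3)cc(=O)c12 | intermediate
16 | siphulin, 2-[(5-heptyl-7-hydroxy-4-oxo-4H-chromen-2-yl)methyl]-4,6-dihydroxybenzoic acid | CCCCCCCc1cc(O)cc2oc(Cc3cc(O)cc(O)c3C(=O)O)cc(=O)c12 | target

**Totals**
Total step count: 11.
Longest linear sequence: 7 steps (steps 1–4, then 9–11; the branch through steps 5–8, then 9–11 is equally long).

**Three steps most likely to fail**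

Step 9, the crossed Claisen condensation. The acceptor ester carries acidic benzylic α-hydrogens, so enolisation or self-condensation of 12 may outrun C-acylation. The fallback replaces the Claisen condensation and the cyclodehydration by an intramolecular Wittig ring closure; it sets out from 6 and 12 and comes back to the route at 15. Ketone 6 is brominated on the acetyl methyl with copper dibromide (CuBr2, EtOAc/CHCl3, reflux) to give 1-[4-(benzyloxy)-2-heptyl-6-hydroxyphenyl]-2-bromoethan-1-one F1. PPh3 in toluene turns this into {2-[4-(benzyloxy)-2-heptyl-6-hydroxyphenyl]-2-oxoethyl}triphenylphosphonium bromide F2, and aqueous Na2CO3/CH2Cl2 gives the stabilised ylide 1-[4-(benzyloxy)-2-heptyl-6-hydroxyphenyl]-2-(triphenylphosphoranylidene)ethan-1-one F3. Separately, LiOH (THF/H2O, 0 °C) hydrolyses only the unhindered methyl ester of 12 to 2-{3,5-bis(benzyloxy)-2-[(benzyloxy)carbonyl]phenyl}acetic acid F4. Esterification of the phenol of F3 with F4 (EDC·HCl, DMAP, CH2Cl2) gives the O-acyl ylide 5-(benzyloxy)-3-heptyl-2-[(triphenylphosphoranylidene)acetyl]phenyl 2-{3,5-bis(benzyloxy)-2-[(benzyloxy)carbonyl]phenyl}acetate F5. Heating F5 in toluene (100 °C) closes the pyranone by Wittig olefination of the aryl ester carbonyl and gives 15, with no strong base and no diketone 14.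

Step 11, the global hydrogenolysis. The chromone C2–C3 double bond may be reduced to the chromanone before the hindered benzyl ester is gone. The fallback sets out from 15 and comes back at 16, and it swaps reductive cleavage for Lewis-acid debenzylation: BCl3 (1 M in CH2Cl2, 8 equiv) with pentamethylbenzene (12 equiv) as benzyl-cation scavenger, CH2Cl2, −78 °C, MeOH quench. This cannot touch the pyranone double bond, stays cold enough to avoid decarboxylation, and makes no new compound (F0).

Step 2, the Friedel–Crafts acetylation. AlCl3 can give regioisomer mixtures and partial demethylation. The fallback sets out from 3 and comes back at 4, building the acetyl group in stages. Vilsmeier–Haack formylation (POCl3, DMF, 0 → 70 °C; water), which is milder and more para-selective, gives 2-heptyl-4,6-dimethoxybenzaldehyde F6. MeMgBr (THF, 0 °C) gives racemic 1-(2-heptyl-4,6-dimethoxyphenyl)ethan-1-ol F7, and Dess–Martin periodinane (CH2Cl2, rt) oxidises it to 4.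

**Further compounds**
F1 | step 9 | 1-[4-(benzyloxy)-2-heptyl-6-hydroxyphenyl]-2-bromoethan-1-one | CCCCCCCc1cc(OCc2ccccc2)cc(O)c1C(=O)CBr
F2 | step 9 | {2-[4-(benzyloxy)-2-heptyl-6-hydroxyphenyl]-2-oxoethyl}triphenylphosphonium bromide | CCCCCCCc1cc(OCc2ccccc2)cc(O)c1C(=O)C[P+](c1ccccc1)(c1ccccc1)c1ccccc1.[Br-]
F3 | step 9 | 1-[4-(benzyloxy)-2-heptyl-6-hydroxyphenyl]-2-(triphenylphosphoranylidene)ethan-1-one | CCCCCCCc1cc(OCc2ccccc2)cc(O)c1C(=O)C=P(c1ccccc1)(c1ccccc1)c1ccccc1
F4 | step 9 | 2-{3,5-bis(benzyloxy)-2-[(benzyloxy)carbonyl]phenyl}acetic acid | OC(=O)Cc1cc(OCc2ccccc2)cc(OCc2ccccc2)c1C(=O)OCc1ccccc1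
F5 | step 9 | 5-(benzyloxy)-3-heptyl-2-[(triphenylphosphoranylidene)acetyl]phenyl 2-{3,5-bis(benzyloxy)-2-[(benzyloxy)carbonyl]phenyl}acetate | CCCCCCCc1cc(OCc2ccccc2)cc(OC(=O)Cc2cc(OCc3ccccc3)cc(OCc3ccccc3)c2C(=O)OCc2ccccc2)c1C(=O)C=P(c1ccccc1)(c1ccccc1)c1ccccc1
F0 | step 11 | none | none
F6 | step 2 | 2-heptyl-4,6-dimethoxybenzaldehyde | CCCCCCCc1cc(OC)cc(OC)c1C=O
F7 | step 2 | 1-(2-heptyl-4,6-dimethoxyphenyl)ethan-1-ol (racemic) | CCCCCCCc1cc(OC)cc(OC)c1C(C)O
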